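The readings were computed for an exercise; scatter was added.

Temperature moves the time at which target peaks, and two views dispute what that means for flasks held for the same time.

| flask | starting material | partner | capture agent | temperature | remark | time |
|---|---|---|---|---|---|---|
| autumn | 0.091 M | 0.67 equiv | 0.091 M | 15 °C | run made earlier |  |
| summer | 0.091 M | 1.5 equiv | 0.091 M | 37 °C | run made earlier |  |
| dusk | 0.18 M | 1 equiv | 0.091 M | 15 °C | run made earlier |  |
| ash | 0.091 M | 1.00 equiv | 0.0910 M | 45 °C |  | 12 min |
| cedar | 0.091 M | 1.00 equiv | 0.0910 M | 25 °C |  | 12 min |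
| larch | 0.091 M | 1.00 equiv | 0.0910 M | 5 °C |  | 12 min |

| run | time / min | target / % | starting material / % |
|---|---|---|---|
| autumn | 4.00 | 0.8 | 78.6 |
| autumn | 8.00 | 3.5 | 69.6 |
| autumn | 12.0 | 5.9 | 65.2 |
| autumn | 20.0 | 9.7 | 53.3 |
| autumn | 25.0 | 10.7 | 50.3 |
| autumn | 40.0 | 13.1 | 45.9 |
| autumn | 60.0 | 11.3 | 42.9 |
| summer | 2.00 | 9.0 | 35.4 |
| summer | 4.00 | 7.8 | 21.7 |
| summer | 6.00 | 5.0 | 16.3 |
| summer | 8.00 | 3.9 | 14.2 |
| summer | 10.0 | 4.8 | 11.3 |
| summer | 12.0 | 4.4 | 11.8 |
| summer | 15.0 | 3.9 | 9.9 |
| dusk | 12.0 | 13.2 | 31.8 |
| dusk | 25.0 | 21.0 | 22.5 |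
| dusk | 40.0 | 25.0 | 17.1 |
| dusk | 50.0 | 25.2 | 15.9 |
| dusk | 60.0 | 26.6 | 13.8 |

(standard deviation of a reading: 1 percentage point)

- the flask with the highest amount of target, in percent of the starting material charged ("all alike" if they lie within 1.5 percentage points) (ash / cedar / larch / all alike)
- final target, as a percentage of the starting material charged, in ash
- final target, as a percentage of the starting material charged, in cedar
- final target, as a percentage of the starting material charged, in larch

- what was read earlier has a scatter of 1 percentage point, one standard deviation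

The yield view reads the balance of partner. In the summer run, 1.5 equiv of partner removed 90.1 % of the starting material by the last reading. So 1.00 equiv of partner should remove 60.1 % in ash. At the highest reading of the autumn run, target was 24.2 % of the starting material gone. Together these give ash 14.5 % of target. Cedar and larch hold the same charge of partner as ash, so this reckoning gives them the same figure. The yield view therefore expects all alike.

The clock view, which is mine, reads peaks. The autumn readings peak near 40.0 min at 15 °C. The summer readings are highest at 2.00 min at 37 °C, the first reading, and the partner charges differ. A steady factor per degree between these gives a peak time of 0.673 min for ash, 10.2 min for cedar and 156 min for larch. Call age the time of a flask over its peak time: for ash 17.8, for cedar 1.17, for larch 0.0769. I expect most target near age one. Below that a flask is still in its lag, and above it the peak has passed.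

The forecast takes the clock side with its own factor. It names cedar, with 3.5 % in ash, 10 % in cedar and 1.5 % in larch. For ash it says “the peak is long past, leaving the plateau”.

The simulation gives 0.452 % in ash, 14.1 % in cedar and 1.95 % in larch, so cedar leads, as the forecast said.

    open intermediate ⇌ target (K = 1.50, k = 0.00255 s⁻¹, Ea = 89.0 kJ mol⁻¹, ΔH = −75.0 kJ mol⁻¹)
    starting material + partner → open intermediate + by-product (k = 0.0396 M⁻¹ s⁻¹, Ea = 60.0 kJ mol⁻¹)
    partner → decomposed reagent (k = 5.32 × 10⁻⁴ s⁻¹, Ea = 92.0 kJ mol⁻¹)
    open intermediate ⇌ isomer of the product (K = 2.80, k = 0.00128 s⁻¹, Ea = 91.0 kJ mol⁻¹, ΔH = −27.0 kJ mol⁻¹)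
    open intermediate + capture agent → trapped intermediate (k = 0.0419 M⁻¹ s⁻¹, Ea = 63.0 kJ mol⁻¹)
    (constants at 25 °C)

Ash, at age 17.8, lost 65.0 % of its starting material, against 60.1 % from the balance. It kept 0.016 % of partner, its limiting reagent, and its target is 0.452 %. The yield view fits cedar, at age 1.17: target there is 21.3 % of the starting material gone, against the 24.2 % read in autumn. The neighbour flask is ash kept at 30 °C. Its peak time reckons to 5.19 min, so its age is 2.31, younger than ash. That neighbour flask ends with 8.56 % of target.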